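All runs were generated by integration on assumed constants.

In a one-step world, target decays at first order with rate constant λ and whatever stands beside it stays put. Then r = [isomer of the product]/[target] grows as exp(λt), and the charge does not enter.

| setting | east | north-east | flask |
|---|---|---|---|
| substrate | 0.062 M | 0.097 M | 0.044 M |
| remark | run made earlier | run made earlier |  |
| time |  |  | 15 d |

| run | time / d | isomer of the product / % | target / % |
|---|---|---|---|
| east | 0.833 | 4 | 56 |
| east | 2.50 | 9 | 37 |
| east | 4.00 | 9 | 23 |
| east | 6.00 | 6 | 14 |
| east | 10.0 | 6 | 9 |
| east | 12.0 | 6 | 5 |
| north-east | 1.04 | 7 | 49 |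
| north-east | 1.67 | 5 | 42 |
| north-east | 2.50 | 10 | 34 |
| north-east | 4.00 | 4 | 22 |
| north-east | 8.00 | 5 | 10 |
| north-east | 12.0 | 5 | 3 |

(readings scatter by 1.5 percentage points)

- ratio of isomer of the product to target at 15 min
- ratio of isomer of the product to target at 15 d

- the earlier runs were read with a standard deviation of 1.5 percentage points

From its first and last target readings, the east run gives λ = 0.216 /d and the north-east run, at a different charge, 0.255 /d. Take 0.236 /d. From 15 min to 15 d, r then grows by 34.2, the ratio gain G.

Now take two extremes. If the isomer forms from substrate beside target, r starts at a branching ratio, the selectivity factor. The first readings of both runs, pooled, give r = 0.105, with their scatter. Run back by λ, that is 0.0842 at 15 min, and G carries it to 2.88 at 15 d. If the isomer forms from target in series, r starts at zero and rises with time, so the same readings give 0.00117 at 15 min. I expect r in the flask, with 0.044 M of substrate, to lie between these two at 15 min, and a loss of isomer lowers the late ratio below the value that G gives.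

The forecast gave 0.02 at 15 min and 2.5 at 15 d, judging: "The isomer therefore looks mostly secondary, though a small parallel route can't be excluded".

The flask gives r = 0.0527 at 15 min, less than 0.0842 and more than 0.00117, and 1.44 at 15 d. At 15 d, target in the flask is still being made, each step taken net, at 0.482 of the rate at which it is used up. G on the flask's early value gives 1.80, more than the flask shows; the flask's own gain in r is 27.3.

    substrate ⇌ target (K = 5.40, k = 0.160 /h)
    substrate ⇌ isomer of the product (K = 2.00, k = 0.00840 /h)
    2 substrate → self-condensation product (k = 0.510 /M/h)
    target → over-reaction product (k = 0.0110 /h)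

The neighbour flask holds 0.18 M of substrate. G, which has no charge in it, takes that flask's 0.0527 to 1.80; the computed ratio at 15 d is 1.50.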